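**Plan**

1. Retrosynthesis: ring C is opened at C3–C4 (intramolecular alkene hydroacylation). The C2=CH2 enol ether goes back to an aryl ester on O1 (ester methylenation), that is, to a ring-A salicylaldehyde and the ring-B benzoic acid. The C8–CH2 bond is cut (Negishi coupling), and the side chain goes back to (R)-limonene oxide (ring cleavage at C1–C2, loss of the old C2 as CO2).
2. Enabling feature: C2 carries only O1, ring B and H, and C3 is an unsubstituted CH2 between C2 and the ring-A acyl carbon C4. C2=C3 can therefore be held as a 1,1-disubstituted enol ether on O1, ortho to a C4 formyl group; adding the formyl C–H across it makes C3–C4, ring C and the C2 stereocentre at once, with nothing to remove afterwards.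
3. Forward order: side-chain iodide from limonene oxide; coupling to C8 of iodinated, bis-silylated 2,4,6-trihydroxybenzaldehyde (ring A); ring B added as an aryl ester on O1 and methylenated; ring C closed last; global desilylation.
4. Stereochemistry: the side-chain centre (2R) is C4 of (R)-limonene (chiral pool, never a reacting carbon). C2 (S) is set by the chiral bisphosphine–rhodium catalyst in the ring closure.
5. Ring-A regiochemistry: O1 is singled out by its hydrogen bond to the formyl group (left free on silylation, directs iodination to C8).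

Key step: step 13

Abbreviations: TBS = tert-butyldimethylsilyl, TES = triethylsilyl; O1, C2, C3, C4, C8 are the flavanone positions of the target.

Remark: the sense of induction in step 13 should be checked on the des-alkyl analogue of 19 and the enantiomer of the ligand chosen so that the 2S series results.

**Route**

Step 1
Reactants: 1 (4R)-limonene 1,2-oxide (commercial cis/trans mixture at the epoxide)
Product: 2 (3R)-6-oxo-3-(prop-1-en-2-yl)heptanal
Conditions: H5IO6 (1.2 equiv), THF/H2O, 0 °C to rt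
Reagents that add atoms: water, O
Why: Periodic acid hydrolyses the epoxide and cleaves the resulting 1,2-diol in one flask (glycol cleavage), so both epoxide isomers should converge on one keto aldehyde while the isopropenyl group and the stereocentre (not α to either carbonyl) are untouched.

Step 2
Reactants: 2 (3R)-6-oxo-3-(prop-1-en-2-yl)heptanal
Product: 3 (3R)-6-oxo-3-(prop-1-en-2-yl)heptanoic acid
Conditions: NaClO2, NaH2PO4, 2-methyl-2-butene, t-BuOH/H2O, 0 °C to rt
Reagents that add atoms: sodium chlorite, [Na+].[O-]Cl=O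
Why: Pinnick oxidation takes the aldehyde to the acid under buffered conditions in which the hypochlorite by-product is trapped by 2-methyl-2-butene, so the methyl ketone and the isopropenyl group should not react.

Step 3
Reactants: 3 (3R)-6-oxo-3-(prop-1-en-2-yl)heptanoic acid
Product: 5 (5S)-5-(iodomethyl)-6-methylhept-6-en-2-one, via Barton ester 4 (not isolated)
Conditions: 1-hydroxypyridine-2(1H)-thione, DCC, DMAP (cat.), CH2Cl2, 0 °C, dark; then CHI3 (3 equiv), hν (tungsten lamp), rt
Reagents that add atoms: iodoform, IC(I)I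
Why: Barton decarboxylative iodination: the thiohydroxamate ester fragments in a radical chain to CO2 and the primary alkyl radical, which should abstract iodine from iodoform faster than a homoallyl radical rearranges, so the adjacent stereocentre is not touched.

Step 4
Reactants: 5 (5S)-5-(iodomethyl)-6-methylhept-6-en-2-one
Product: 6 (5S)-5-(iodomethyl)-2,6-dimethylhept-6-en-2-ol
Conditions: MeMgBr (1.2 equiv), Et2O, −78 °C; AcOH/THF quench at −78 °C
Reagents that add atoms: methylmagnesium bromide, C[Mg]Br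
Why: Grignard addition to the methyl ketone at −78 °C is much faster than any reaction of MeMgBr with the primary iodide, and the cold acidic quench should prevent Williamson closure of the alkoxide onto the iodide.

Step 5
Reactants: 6 (5S)-5-(iodomethyl)-2,6-dimethylhept-6-en-2-ol
Product: 7 triethyl{[(5S)-5-(iodomethyl)-2,6-dimethylhept-6-en-2-yl]oxy}silane
Conditions: TESOTf, 2,6-lutidine, CH2Cl2, −78 to 0 °C
Reagents that add atoms: triethylsilyl trifluoromethanesulfonate, CC[Si](CC)(CC)OS(=O)(=O)C(F)(F)F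
Why: Silylation with the silyl triflate and a hindered pyridine base protects the tertiary alcohol, which would otherwise quench the organozinc of step 8 and consume the titanium reagent of step 12.

Step 6
Reactants: 8 2,4,6-trihydroxybenzaldehyde
Product: 9 4,6-bis(TBSO)-2-hydroxybenzaldehyde
Conditions: TBSCl (2.1 equiv), imidazole, CH2Cl2/DMF, 0 °C
Reagents that add atoms: tert-butyldimethylsilyl chloride, CC(C)(C)[Si](C)(C)Cl
Why: The 4-OH and one ortho OH are silylated while the last ortho OH, locked in a hydrogen bond to the formyl group, should stay free (the chelation control familiar from 2-hydroxy-4,6-dialkoxy phloroglucinol aldehydes and ketones), and this single free phenol becomes O1.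

Step 7
Reactants: 9 4,6-bis(TBSO)-2-hydroxybenzaldehyde
Product: 10 4,6-bis(TBSO)-2-hydroxy-3-iodobenzaldehyde
Conditions: NIS (1.05 equiv), MeCN, 0 °C to rt, dark
Reagents that add atoms: N-iodosuccinimide, O=C1CCC(=O)N1I
Why: Electrophilic aromatic iodination should take place ortho to the free hydroxyl (C3, flanked by OH and one silyloxy group) and not at C5 between the two bulky silyloxy groups, which marks the future C8.

Step 8
Reactants: 7 triethyl{[(5S)-5-(iodomethyl)-2,6-dimethylhept-6-en-2-yl]oxy}silane; 10 4,6-bis(TBSO)-2-hydroxy-3-iodobenzaldehyde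
Product: 12 4,6-bis(TBSO)-2-hydroxy-3-{(2R)-5-methyl-2-(prop-1-en-2-yl)-5-(TESO)hexyl}benzaldehyde, via alkylzinc iodide 11 (not isolated)
Conditions: 7, Zn dust (BrCH2CH2Br and Me3SiCl activation), LiCl, THF, 40 °C; then added over 1 h to 10, Pd(OAc)2 (3 mol %), SPhos (6 mol %), THF, 25 to 45 °C
Reagents that add atoms: none
Why: Negishi sp3–sp2 coupling: the LiCl-solubilised primary alkylzinc iodide tolerates the aldehyde and silyl ethers, SPhos-ligated zerovalent palladium inserts into the di-ortho-substituted C–I bond, slow addition lets coupling outrun protonolysis by the chelated phenol, and the stereocentre β to zinc is not involved.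

Step 9
Reactants: 13 4-hydroxy-2-methoxybenzoic acid
Product: 15 4-(TBSO)-2-methoxybenzoic acid, via silyl ester 14 (not isolated)
Conditions: TBSCl (2.3 equiv), imidazole, DMF, rt; then AcOH, THF/H2O, rt
Reagents that add atoms: tert-butyldimethylsilyl chloride, CC(C)(C)[Si](C)(C)Cl
Why: Exhaustive silylation followed by selective hydrolysis of the far more labile silyl ester leaves the aryl silyl ether, a standard protection of a phenolic acid.

Step 10
Reactants: 12 4,6-bis(TBSO)-2-hydroxy-3-{(2R)-5-methyl-2-(prop-1-en-2-yl)-5-(TESO)hexyl}benzaldehyde; 15 4-(TBSO)-2-methoxybenzoic acid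
Product: 16 3,5-bis(TBSO)-2-formyl-6-{(2R)-5-methyl-2-(prop-1-en-2-yl)-5-(TESO)hexyl}phenyl 4-(TBSO)-2-methoxybenzoate
Conditions: EDC·HCl, DMAP (1 equiv), CH2Cl2, rt
Reagents that add atoms: none
Why: Steglich esterification through the acylpyridinium ion should acylate even the hindered, hydrogen-bonded phenol O1, and the aryl ester then holds O1, C2 and ring B in the connectivity of the target.

Step 11
Reactants: 16 3,5-bis(TBSO)-2-formyl-6-{(2R)-5-methyl-2-(prop-1-en-2-yl)-5-(TESO)hexyl}phenyl 4-(TBSO)-2-methoxybenzoate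
Product: 17 3,5-bis(TBSO)-2-(dimethoxymethyl)-6-{(2R)-5-methyl-2-(prop-1-en-2-yl)-5-(TESO)hexyl}phenyl 4-(TBSO)-2-methoxybenzoate
Conditions: HC(OMe)3, MeOH, PPTS (2 mol %), 0 °C to rt; Et3N quench
Reagents that add atoms: trimethyl orthoformate, COC(OC)OC; methanol, CO
Why: Acid-catalysed acetalisation with the orthoformate as water scavenger masks the aldehyde, which would otherwise be methylenated before the ester in step 12, while the aryl ester and the silyl ethers should tolerate PPTS.

Step 12
Reactants: 17 3,5-bis(TBSO)-2-(dimethoxymethyl)-6-{(2R)-5-methyl-2-(prop-1-en-2-yl)-5-(TESO)hexyl}phenyl 4-(TBSO)-2-methoxybenzoate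
Product: 19 4,6-bis(TBSO)-2-({1-[4-(TBSO)-2-methoxyphenyl]ethenyl}oxy)-3-{(2R)-5-methyl-2-(prop-1-en-2-yl)-5-(TESO)hexyl}benzaldehyde, via enol ether acetal 18 (not isolated)
Conditions: Cp2TiMe2 (3 equiv), PhMe, 70 °C, dark; then SiO2, 10% aq. oxalic acid, CH2Cl2, 0 °C
Reagents that add atoms: dimethyltitanocene, C[Ti+2]C.[cH-]1cccc1.[cH-]1cccc1
Why: Petasis methylenation turns the aryl benzoate into the 1-aryloxy-1-arylethene (the classical titanium-carbene olefination of aryl esters) under non-acidic conditions that spare the acetal, and the 2,4,6-trioxygenated benzaldehyde acetal should then be hydrolysed by weak acid far faster than the aryl enol ether.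

Step 13
Reactants: 19 4,6-bis(TBSO)-2-({1-[4-(TBSO)-2-methoxyphenyl]ethenyl}oxy)-3-{(2R)-5-methyl-2-(prop-1-en-2-yl)-5-(TESO)hexyl}benzaldehyde
Product: 20 (2S)-5,7-bis(TBSO)-2-[4-(TBSO)-2-methoxyphenyl]-8-{(2R)-5-methyl-2-(prop-1-en-2-yl)-5-(TESO)hexyl}-2,3-dihydro-4H-chromen-4-one
Conditions: [RhCl(cod)]2 (2.5 mol %; cod = 1,5-cyclooctadiene), DTBM-SEGPHOS (5.5 mol %; the enantiomer that delivers 2S), Na[B(3,5-(CF3)2C6H3)4] (5 mol %), 1,4-dioxane, 70 °C
Reagents that add atoms: none
Why: Proposed new method: the cationic monovalent rhodium–bisphosphine complex adds oxidatively into the formyl C4–H bond to give an acyl rhodium hydride (trivalent rhodium), the C2=C3 enol ether held by O1 inserts into Rh–H with hydride going to C2 and rhodium to the unsubstituted C3, and C–C reductive elimination from the seven-membered acyl–alkyl rhodacycle forms C3–C4. The closest known reaction type is the rhodium-catalysed enantioselective intramolecular hydroacylation of 1,1-disubstituted alkenes in ortho-allyl- and ortho-vinylbenzaldehydes to 3-substituted tetralones and indanones; here the benzylic CH2 of the tether is replaced by O1 and the alkene is an enol ether. Ring C closes in the 6-endo-trig mode. The only new stereocentre, C2, is set in the hydride-insertion step by the chiral bisphosphine (delivery to the Re face of C2 gives 2S), the remote side-chain centre having no say. The step needs endo over exo regioselectivity, secured by the 1,1-disubstitution at C2 (the exo path would need a tertiary α-oxy alkyl–rhodium and a quaternary centre), and reductive elimination faster than decarbonylation or β-aryloxide loss, for which the chelating ligand, the O1 donor and the endocyclic C2–O1 bond of the rhodacycle are relied on. The isopropenyl group is remote and 1,1-disubstituted and should not compete with the tethered alkene.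

Step 14
Reactants: 20 (2S)-5,7-bis(TBSO)-2-[4-(TBSO)-2-methoxyphenyl]-8-{(2R)-5-methyl-2-(prop-1-en-2-yl)-5-(TESO)hexyl}-2,3-dihydro-4H-chromen-4-one
Product: 21 (2S)-5,7-dihydroxy-2-(4-hydroxy-2-methoxyphenyl)-8-[(2R)-5-hydroxy-5-methyl-2-(prop-1-en-2-yl)hexyl]-2,3-dihydro-4H-chromen-4-one
Conditions: HF·pyridine, pyridine, THF, 0 °C to rt
Reagents that add atoms: none
Why: Fluoride-mediated desilylation under buffered conditions should remove the three aryl silyl ethers and the tertiary TES ether without exposing the flavanone to base (no retro-oxa-Michael opening, C2 retained) or the isopropenyl group and tertiary alcohol to strong acid.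

**Compound list**

1 | (4R)-1-methyl-4-(prop-1-en-2-yl)-7-oxabicyclo[4.1.0]heptane, (+)-limonene 1,2-oxide, cis/trans mixture | CC12OC1C[C@@H](CC2)C(C)=C | starting material
2 | (3R)-6-oxo-3-(prop-1-en-2-yl)heptanal | O=CC[C@@H](CCC(C)=O)C(C)=C | intermediate
3 | (3R)-6-oxo-3-(prop-1-en-2-yl)heptanoic acid | OC(=O)C[C@@H](CCC(C)=O)C(C)=C | intermediate
4 | 2-thioxopyridin-1(2H)-yl (3R)-6-oxo-3-(prop-1-en-2-yl)heptanoate (Barton ester, not isolated) | O=C(C[C@@H](CCC(C)=O)C(C)=C)On1ccccc1=S | intermediate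
5 | (5S)-5-(iodomethyl)-6-methylhept-6-en-2-one | IC[C@@H](CCC(C)=O)C(C)=C | intermediate
6 | (5S)-5-(iodomethyl)-2,6-dimethylhept-6-en-2-ol | IC[C@@H](CCC(C)(C)O)C(C)=C | intermediate
7 | triethyl{[(5S)-5-(iodomethyl)-2,6-dimethylhept-6-en-2-yl]oxy}silane | IC[C@@H](CCC(C)(C)O[Si](CC)(CC)CC)C(C)=C | intermediate
8 | 2,4,6-trihydroxybenzaldehyde | O=Cc1c(O)cc(O)cc1O | starting material
9 | 4,6-bis[(tert-butyldimethylsilyl)oxy]-2-hydroxybenzaldehyde | O=Cc1c(O)cc(O[Si](C)(C)C(C)(C)C)cc1O[Si](C)(C)C(C)(C)C | intermediate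
10 | 4,6-bis[(tert-butyldimethylsilyl)oxy]-2-hydroxy-3-iodobenzaldehyde | O=Cc1c(O)c(I)c(O[Si](C)(C)C(C)(C)C)cc1O[Si](C)(C)C(C)(C)C | intermediate
11 | {(2S)-5-methyl-2-(prop-1-en-2-yl)-5-[(triethylsilyl)oxy]hexyl}zinc iodide (not isolated) | I[Zn]C[C@@H](CCC(C)(C)O[Si](CC)(CC)CC)C(C)=C | intermediate
12 | 4,6-bis(TBSO)-2-hydroxy-3-{(2R)-5-methyl-2-(prop-1-en-2-yl)-5-[(triethylsilyl)oxy]hexyl}benzaldehyde | C=C(C)[C@H](CCC(C)(C)O[Si](CC)(CC)CC)Cc1c(O[Si](C)(C)C(C)(C)C)cc(O[Si](C)(C)C(C)(C)C)c(C=O)c1O | intermediate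
13 | 4-hydroxy-2-methoxybenzoic acid | COc1cc(O)ccc1C(=O)O | starting material
14 | tert-butyldimethylsilyl 4-[(tert-butyldimethylsilyl)oxy]-2-methoxybenzoate (not isolated) | COc1cc(O[Si](C)(C)C(C)(C)C)ccc1C(=O)O[Si](C)(C)C(C)(C)C | intermediate
15 | 4-[(tert-butyldimethylsilyl)oxy]-2-methoxybenzoic acid | COc1cc(O[Si](C)(C)C(C)(C)C)ccc1C(=O)O | intermediate
16 | 3,5-bis(TBSO)-2-formyl-6-{(2R)-5-methyl-2-(prop-1-en-2-yl)-5-(TESO)hexyl}phenyl 4-(TBSO)-2-methoxybenzoate | C=C(C)[C@H](CCC(C)(C)O[Si](CC)(CC)CC)Cc1c(O[Si](C)(C)C(C)(C)C)cc(O[Si](C)(C)C(C)(C)C)c(C=O)c1OC(=O)c1ccc(O[Si](C)(C)C(C)(C)C)cc1OC | intermediate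
17 | 3,5-bis(TBSO)-2-(dimethoxymethyl)-6-{(2R)-5-methyl-2-(prop-1-en-2-yl)-5-(TESO)hexyl}phenyl 4-(TBSO)-2-methoxybenzoate | C=C(C)[C@H](CCC(C)(C)O[Si](CC)(CC)CC)Cc1c(O[Si](C)(C)C(C)(C)C)cc(O[Si](C)(C)C(C)(C)C)c(C(OC)OC)c1OC(=O)c1ccc(O[Si](C)(C)C(C)(C)C)cc1OC | intermediate
18 | 1,5-bis(TBSO)-2-(dimethoxymethyl)-3-({1-[4-(TBSO)-2-methoxyphenyl]ethenyl}oxy)-4-{(2R)-5-methyl-2-(prop-1-en-2-yl)-5-(TESO)hexyl}benzene (not isolated) | C=C(C)[C@H](CCC(C)(C)O[Si](CC)(CC)CC)Cc1c(O[Si](C)(C)C(C)(C)C)cc(O[Si](C)(C)C(C)(C)C)c(C(OC)OC)c1OC(=C)c1ccc(O[Si](C)(C)C(C)(C)C)cc1OC | intermediate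
19 | 4,6-bis(TBSO)-2-({1-[4-(TBSO)-2-methoxyphenyl]ethenyl}oxy)-3-{(2R)-5-methyl-2-(prop-1-en-2-yl)-5-(TESO)hexyl}benzaldehyde | C=C(C)[C@H](CCC(C)(C)O[Si](CC)(CC)CC)Cc1c(O[Si](C)(C)C(C)(C)C)cc(O[Si](C)(C)C(C)(C)C)c(C=O)c1OC(=C)c1ccc(O[Si](C)(C)C(C)(C)C)cc1OC | intermediate
20 | (2S)-5,7-bis(TBSO)-2-[4-(TBSO)-2-methoxyphenyl]-8-{(2R)-5-methyl-2-(prop-1-en-2-yl)-5-(TESO)hexyl}-2,3-dihydro-4H-chromen-4-one | C=C(C)[C@H](CCC(C)(C)O[Si](CC)(CC)CC)Cc1c(O[Si](C)(C)C(C)(C)C)cc(O[Si](C)(C)C(C)(C)C)c2c1O[C@H](c1ccc(O[Si](C)(C)C(C)(C)C)cc1OC)CC2=O | intermediate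
21 | (2S)-5,7-dihydroxy-2-(4-hydroxy-2-methoxyphenyl)-8-[(2R)-5-hydroxy-5-methyl-2-(prop-1-en-2-yl)hexyl]-2,3-dihydro-4H-chromen-4-one | C=C(C)[C@H](CCC(C)(C)O)Cc1c(O)cc(O)c2c1O[C@H](c1ccc(O)cc1OC)CC2=O | target

**Summary**

Total step count: 14. Longest linear sequence: 11 steps (steps 1–5, 8, 10–14).

Steps most likely to fail:

1. Step 13 (Proposed new method). The acyl rhodium hydride at the di-ortho-substituted aldehyde may lose CO before the enol ether inserts. The cationic metal may instead act as a Lewis acid and trigger a Prins-type addition of the enol ether to the aldehyde. Hydride delivery to C2 may also show poor facial selectivity. The fallback uses known chemistry, sets out from 12 and returns at 20. Aldehyde 12 is treated with HC≡CMgBr (THF, −20 °C) to give the propargylic alcohol F1, which is oxidised with MnO2 (CH2Cl2) to the ynone F2. With Et3N (CH2Cl2, rt) this should close by 6-endo-dig oxa-Michael addition to the chromone F3. Palladium-catalysed asymmetric conjugate addition of the arylboronic acid F4 (Pd(OCOCF3)2, t-BuPyOx ligand of the hand that gives 2S, NH4PF6, H2O, ClCH2CH2Cl, 60 °C), a reaction type established for chromones, should then give 20.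

2. Step 8. The alkylzinc may be protonated by the phenol before it couples, oxidative addition at the electron-rich, doubly flanked C–I bond may be slow, and the radical stage of zinc insertion may allow some 1,2-vinyl shift of the homoallyl unit. The fallback sets out from 10, 15 and 7 and returns at 16. Phenol 10 is first esterified with acid 15 (EDC·HCl, DMAP, CH2Cl2) to the aryl ester F5, which has no acidic proton and a less electron-rich C–I bond. Iodide 7 is converted by polar lithium–iodine exchange (t-BuLi, Et2O, −78 °C) into the alkyllithium F6 and trapped with 9-methoxy-9-borabicyclo[3.3.1]nonane as the borinate F7. B-alkyl Suzuki–Miyaura coupling of F7 with F5 (PdCl2(dppf), AsPh3, DMF/THF, rt, no added base) should give 16 directly, and step 10 is then omitted.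

3. Step 12. Methylenation of the doubly ortho-substituted ester may stall, and the acid-labile enol ether may be hydrolysed together with the acetal or on silica. The fallback sets out from 12 and returns at 19, and avoids both the ester and the acetal. Phenol 12 is O-vinylated in a copper-mediated oxidative coupling (Chan–Lam type) with the alkenylboronate F8 (Cu(OAc)2, pyridine, 4 Å molecular sieves, CH2Cl2, air, rt), which should give 19 with the aldehyde never masked.

Further compounds
F1 | step 13 | 1-[4,6-bis(TBSO)-2-hydroxy-3-{(2R)-5-methyl-2-(prop-1-en-2-yl)-5-(TESO)hexyl}phenyl]prop-2-yn-1-ol | C=C(C)[C@H](CCC(C)(C)O[Si](CC)(CC)CC)Cc1c(O[Si](C)(C)C(C)(C)C)cc(O[Si](C)(C)C(C)(C)C)c(C(O)C#C)c1O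
F2 | step 13 | 1-[4,6-bis(TBSO)-2-hydroxy-3-{(2R)-5-methyl-2-(prop-1-en-2-yl)-5-(TESO)hexyl}phenyl]prop-2-yn-1-one | C=C(C)[C@H](CCC(C)(C)O[Si](CC)(CC)CC)Cc1c(O[Si](C)(C)C(C)(C)C)cc(O[Si](C)(C)C(C)(C)C)c(C(=O)C#C)c1O
F3 | step 13 | 5,7-bis(TBSO)-8-{(2R)-5-methyl-2-(prop-1-en-2-yl)-5-(TESO)hexyl}-4H-chromen-4-one | C=C(C)[C@H](CCC(C)(C)O[Si](CC)(CC)CC)Cc1c(O[Si](C)(C)C(C)(C)C)cc(O[Si](C)(C)C(C)(C)C)c2c1OC=CC2=O
F4 | step 13 | {4-[(tert-butyldimethylsilyl)oxy]-2-methoxyphenyl}boronic acid | COc1cc(O[Si](C)(C)C(C)(C)C)ccc1B(O)O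
F5 | step 8 | 3,5-bis(TBSO)-2-formyl-6-iodophenyl 4-(TBSO)-2-methoxybenzoate | O=Cc1c(OC(=O)c2ccc(O[Si](C)(C)C(C)(C)C)cc2OC)c(I)c(O[Si](C)(C)C(C)(C)C)cc1O[Si](C)(C)C(C)(C)C
F6 | step 8 | {(2S)-5-methyl-2-(prop-1-en-2-yl)-5-[(triethylsilyl)oxy]hexyl}lithium | [Li]C[C@@H](CCC(C)(C)O[Si](CC)(CC)CC)C(C)=C
F7 | step 8 | lithium 9-methoxy-9-{(2S)-5-methyl-2-(prop-1-en-2-yl)-5-[(triethylsilyl)oxy]hexyl}-9-boranuidabicyclo[3.3.1]nonane | [Li+].CO[B-]1(C[C@@H](CCC(C)(C)O[Si](CC)(CC)CC)C(C)=C)C2CCCC1CCC2
F8 | step 12 | 2-{1-[4-(TBSO)-2-methoxyphenyl]ethenyl}-4,4,5,5-tetramethyl-1,3,2-dioxaborolane | C=C(B1OC(C)(C)C(C)(C)O1)c1ccc(O[Si](C)(C)C(C)(C)C)cc1OC
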